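## Retrosynthetic overview

1. Myrtucommulone A ⇐ twofold SmI2 removal of tertiary hydroxyls from an (R,R)-bis-α-ketol, in which the bridging stereocentres cannot scramble by retro-Michael reaction.
2. Bis-α-ketol ⇐ two invertive Friedel–Crafts openings of an (R)-spiro-epoxide by isobutyrylphloroglucinol, so the C–C bonds form with transfer of a pre-set C–O stereocentre.
3. (R)-Spiro-epoxide ⇐ catalytic asymmetric nucleophilic epoxidation of isobutylidenesyncarpic acid; the stereodefining event is C–O bond formation at the future bridging carbon.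
4. Isobutylidenesyncarpic acid ⇐ syncarpic acid + isobutyraldehyde; syncarpic acid ⇐ 2',4',6'-trihydroxyacetophenone (C-tetramethylation, deacetylation); isobutyrylphloroglucinol ⇐ phloroglucinol + isobutyryl chloride.
5. Ring order: both carbocycles come from aromatic starting materials; the only ring made on the way is the oxirane (closed in step 4, opened in step 6).

The sense of induction of the catalyst of step 4 is to be established on the first run; enol/keto tautomers are drawn as in the target SMILES.

## Route

Step 1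
Reactants: 1 2',4',6'-trihydroxyacetophenone
Product: 2 acetylsyncarpic acid (2-acetyl-3-hydroxy-4,4,6,6-tetramethylcyclohex-2-ene-1,5-dione)
Conditions: NaOMe (5 equiv), MeI (6 equiv), MeOH, 0 °C → reflux
Reagents that add atoms: iodomethane, CI
Why: Exhaustive dearomatising C-methylation (enolate C-alkylation) of the phloroglucinol polyanion; the acetyl group blocks the third ring carbon, so exactly four methyls enter as two gem-dimethyl pairs.

Step 2
Reactants: 2 acetylsyncarpic acid
Product: 3 syncarpic acid (3-hydroxy-4,4,6,6-tetramethylcyclohex-2-ene-1,5-dione)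
Conditions: 6 M aq. HCl, reflux
Reagents that add atoms: none
Why: Acid-mediated retro-Claisen deacylation of the β-triketone removes the acetyl blocking group as acetic acid.

Step 3
Reactants: 3 syncarpic acid; 4 isobutyraldehyde
Product: 6 isobutylidenesyncarpic acid, via Mannich base 5 (not isolated)
Conditions: piperidine (1.05 equiv), CH2Cl2, 0 °C → rt; then 1 M aq. HCl, rt
Reagents that add atoms: none
Why: Mannich condensation of the cyclic 1,3-dione with the aldehyde and amine, then acid-triggered β-elimination of piperidine (Knoevenagel condensation via the Mannich base); the two flanking carbonyls are equivalent, so the alkene has no E/Z issue.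

Step 4
Reactants: 6 isobutylidenesyncarpic acid
Product: 8 (2R)-5,5,7,7-tetramethyl-2-(propan-2-yl)-1-oxaspiro[2.5]octane-4,6,8-trione, via peroxide adduct 7 (not isolated)
Conditions: epi-quinine- or epi-quinidine-derived 3,5-bis(trifluoromethyl)phenyl thiourea (10 mol %, the pseudo-enantiomer that gives the (R)-epoxide), tBuOOH (1.3 equiv, in decane), toluene, −20 °C
Reagents that add atoms: tert-butyl hydroperoxide, CC(C)(C)OO
Why: Asymmetric Weitz–Scheffer nucleophilic epoxidation under bifunctional amine–thiourea catalysis: the quinuclidine-activated peroxide adds to one face of the thiourea-bound alkylidene trione, this C–O bond formation setting the (R) centre, and the enolate then closes on the proximal peroxide oxygen with loss of tert-butoxide.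

Step 5
Reactants: 9 phloroglucinol; 10 isobutyryl chloride
Product: 11 isobutyrylphloroglucinol (2-methyl-1-(2,4,6-trihydroxyphenyl)propan-1-one)
Conditions: AlCl3 (3.5 equiv), PhNO2/CH2Cl2, 0 → 45 °C; aq. HCl work-up
Reagents that add atoms: none
Why: Friedel–Crafts acylation of the very electron-rich arene stops at mono-acylation because the aryl ketone–AlCl3 complex deactivates the ring.

Step 6
Reactants: 11 isobutyrylphloroglucinol; 8 (R)-spiro-epoxide (2.2 equiv)
Product: 13 (R,R)-bis-α-ketol, via mono-adduct 12 (not isolated)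
Conditions: TfOH (5 mol %), (CF3)2CHOH, −20 → 0 °C
Reagents that add atoms: none
Why: Proposed new method: stereospecific arylative opening of a 2,2-diacyl spiro-epoxide by a phloroglucinol ring carbon — the diacyl-substituted spiro carbon can neither ionise nor be attacked, and the three ketones suppress cation formation at the CH(iPr) carbon, so under TfOH/HFIP hydrogen-bond activation the free ring carbons of 11 and then of 12 should attack that carbon anti to the departing oxygen in a borderline-SN2 Friedel–Crafts alkylation (spatial inversion; the descriptor stays R), giving tertiary ketols that cannot epimerise by retro-Michael; the closest known reaction types are the acid-catalysed enantiospecific Friedel–Crafts opening of electron-poor and aliphatic epoxides in HFIP and the SN2 opening of gem-diacceptor epoxides at the distal carbon by heteroatom nucleophiles.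

Step 7
Reactants: 13 (R,R)-bis-α-ketol
Product: 15 (R,R)-myrtucommulone A, via mono-ketol 14 (not isolated)
Conditions: SmI2 (5 equiv), THF/MeOH (10:1), −78 °C; NaH2PO4 buffer (pH 5) work-up
Reagents that add atoms: none
Why: SmI2 reductive cleavage of α-hydroxy ketones (α-heterosubstituted ketone reduction): ketyl formation and β-elimination of hydroxide give the stabilised syncarpyl enolate, protonated to the enol on work-up; the bridging stereocentres are not touched.

## Compound list

1 | 2',4',6'-trihydroxyacetophenone | CC(=O)c1c(O)cc(O)cc1O | starting material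
2 | acetylsyncarpic acid (2-acetyl-3-hydroxy-4,4,6,6-tetramethylcyclohex-2-ene-1,5-dione) | CC(=O)C1=C(O)C(C)(C)C(=O)C(C)(C)C1=O | intermediate
3 | syncarpic acid (3-hydroxy-4,4,6,6-tetramethylcyclohex-2-ene-1,5-dione) | CC1(C)C(=O)C=C(O)C(C)(C)C1=O | intermediate
4 | isobutyraldehyde (2-methylpropanal) | CC(C)C=O | starting material
5 | Mannich base, racemic (3-hydroxy-4,4,6,6-tetramethyl-2-[2-methyl-1-(piperidin-1-yl)propyl]cyclohex-2-ene-1,5-dione) | CC(C)C(N1CCCCC1)C1=C(O)C(C)(C)C(=O)C(C)(C)C1=O | intermediate
6 | isobutylidenesyncarpic acid (2,2,4,4-tetramethyl-6-(2-methylpropylidene)cyclohexane-1,3,5-trione) | CC(C)C=C1C(=O)C(C)(C)C(=O)C(C)(C)C1=O | intermediate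
7 | peroxide adduct (2-[(1R)-1-(tert-butylperoxy)-2-methylpropyl]-3-hydroxy-4,4,6,6-tetramethylcyclohex-2-ene-1,5-dione, present as its enolate) | CC(C)[C@@H](OOC(C)(C)C)C1=C(O)C(C)(C)C(=O)C(C)(C)C1=O | intermediate
8 | (2R)-5,5,7,7-tetramethyl-2-(propan-2-yl)-1-oxaspiro[2.5]octane-4,6,8-trione | CC(C)[C@H]1OC12C(=O)C(C)(C)C(=O)C(C)(C)C2=O | intermediate
9 | phloroglucinol (benzene-1,3,5-triol) | Oc1cc(O)cc(O)c1 | starting material
10 | isobutyryl chloride (2-methylpropanoyl chloride) | CC(C)C(Cl)=O | starting material
11 | isobutyrylphloroglucinol (2-methyl-1-(2,4,6-trihydroxyphenyl)propan-1-one) | CC(C)C(=O)c1c(O)cc(O)cc1O | intermediate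
12 | mono-adduct (2-hydroxy-4,4,6,6-tetramethyl-2-{(1R)-2-methyl-1-[2,4,6-trihydroxy-3-(2-methylpropanoyl)phenyl]propyl}cyclohexane-1,3,5-trione) | CC(C)C(=O)c1c(O)cc(O)c([C@H](C2(O)C(=O)C(C)(C)C(=O)C(C)(C)C2=O)C(C)C)c1O | intermediate
13 | (R,R)-bis-α-ketol (2,2'-{[2,4,6-trihydroxy-5-(2-methylpropanoyl)-1,3-phenylene]bis[(1R)-2-methylpropane-1,1-diyl]}bis(2-hydroxy-4,4,6,6-tetramethylcyclohexane-1,3,5-trione)) | CC(C)C(=O)c1c(O)c([C@H](C2(O)C(=O)C(C)(C)C(=O)C(C)(C)C2=O)C(C)C)c(O)c([C@H](C2(O)C(=O)C(C)(C)C(=O)C(C)(C)C2=O)C(C)C)c1O | intermediate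
14 | mono-ketol (one arm already the syncarpyl enol, the other still the 2-hydroxy-trione; both bridging carbons R) | CC(C)C(=O)c1c(O)c([C@H](C2=C(O)C(C)(C)C(=O)C(C)(C)C2=O)C(C)C)c(O)c([C@H](C2(O)C(=O)C(C)(C)C(=O)C(C)(C)C2=O)C(C)C)c1O | intermediate
15 | (R,R)-myrtucommulone A (2,2'-{[2,4,6-trihydroxy-5-(2-methylpropanoyl)-1,3-phenylene]bis[(1R)-2-methylpropane-1,1-diyl]}bis(3-hydroxy-4,4,6,6-tetramethylcyclohex-2-ene-1,5-dione)) | CC(C)C(=O)c1c(O)c([C@H](C2=C(O)C(C)(C)C(=O)C(C)(C)C2=O)C(C)C)c(O)c([C@H](C2=C(O)C(C)(C)C(=O)C(C)(C)C2=O)C(C)C)c1O | target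

## Step count and risks

Total step count: 7. Longest linear sequence: 6 (steps 1, 2, 3, 4, 6, 7); step 5 is the one-step side branch.

**Step 6 (proposed new step).**
- Risks: the attacked carbon is a hindered secondary centre next to a quaternary carbon; the acid may trigger an acyl or hydride shift of the epoxide; any SN1 leakage gives the meso isomer.
- Mitigating point: two stereospecific couplings amplify purity. Epoxide of 95 % ee gives (R,R) : meso : (S,S) ≈ 95 : 5 : 0.06, so after removal of meso-13 the chiral isomer is above 99.8 % ee.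
- Fallback (known chemistry): set out from isobutylidenesyncarpic acid 6 and isobutyrylphloroglucinol 11 and bypass 8 and 13. The established base-mediated Friedel–Crafts-type double Michael addition (NaH, THF, rt) gives 15 directly, together with the (S,S)-enantiomer of myrtucommulone A F2 and meso-(R,S)-myrtucommulone A F3. Preparative HPLC on a chiral stationary phase isolates the (R,R)-isomer, and the route is rejoined at 15.

**Step 4.**
- Risks: the amine catalyst can deprotonate the γ-hydrogen of 6 to an unreactive dienolate, and enantioselectivity for an aliphatic alkylidene trione is unproven.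
- Fallback: set out from 6 and run a racemic Weitz–Scheffer epoxidation (30 % H2O2, NaHCO3, MeOH/H2O, 0 °C). This gives 8 as a 1:1 mixture with (2S)-5,5,7,7-tetramethyl-2-(propan-2-yl)-1-oxaspiro[2.5]octane-4,6,8-trione F1. Resolution by preparative SFC on amylose tris(3,5-dimethylphenylcarbamate) replaces asymmetric catalysis, and the route is rejoined at 8.

**Step 7.**
- Risks: sluggish expulsion of a free tertiary hydroxide, over-reduction, or epimerisation of the product enol during work-up.
- Fallback: set out from 13 and peracetylate (Ac2O, Et3N, DMAP, CH2Cl2, with Sc(OTf)3 catalysis if the tertiary hydroxyls resist) to the pentaacetate of the bis-ketol F4. SmI2 (THF, −78 °C) then cleaves the two α-acetoxy ketones, a far better leaving group, to give 2,4,6-tri-O-acetyl-myrtucommulone A F5. Brief methanolysis (K2CO3 cat., MeOH, 0 °C) removes the aryl acetates, and the route is rejoined at 15.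

## Further compounds

F1 | step 4 | (2S)-5,5,7,7-tetramethyl-2-(propan-2-yl)-1-oxaspiro[2.5]octane-4,6,8-trione | CC(C)[C@@H]1OC12C(=O)C(C)(C)C(=O)C(C)(C)C2=O
F2 | step 6 | (S,S)-myrtucommulone A | CC(C)C(=O)c1c(O)c([C@@H](C2=C(O)C(C)(C)C(=O)C(C)(C)C2=O)C(C)C)c(O)c([C@@H](C2=C(O)C(C)(C)C(=O)C(C)(C)C2=O)C(C)C)c1O
F3 | step 6 | meso-(R,S)-myrtucommulone A | CC(C)C(=O)c1c(O)c([C@H](C2=C(O)C(C)(C)C(=O)C(C)(C)C2=O)C(C)C)c(O)c([C@@H](C2=C(O)C(C)(C)C(=O)C(C)(C)C2=O)C(C)C)c1O
F4 | step 7 | pentaacetate of the (R,R)-bis-α-ketol (three aryl acetates, two tertiary acetates) | CC(C)C(=O)c1c(OC(C)=O)c([C@H](C2(OC(C)=O)C(=O)C(C)(C)C(=O)C(C)(C)C2=O)C(C)C)c(OC(C)=O)c([C@H](C2(OC(C)=O)C(=O)C(C)(C)C(=O)C(C)(C)C2=O)C(C)C)c1OC(C)=O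
F5 | step 7 | 2,4,6-tri-O-acetyl-(R,R)-myrtucommulone A | CC(C)C(=O)c1c(OC(C)=O)c([C@H](C2=C(O)C(C)(C)C(=O)C(C)(C)C2=O)C(C)C)c(OC(C)=O)c([C@H](C2=C(O)C(C)(C)C(=O)C(C)(C)C2=O)C(C)C)c1OC(C)=O
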